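**Retrosynthetic overview**

- The strategy rests on ring D: a benzene-1,4-diol whose C2 carries the CH2CH2 bridge to ring C. This is the reduced form of a 2-alkyl-1,4-benzoquinone, so ring D can arrive complete, with both oxygens, as 1,4-benzoquinone.
- Key disconnection: the bond between the bridge CH2 and C2 of ring D. A 3-arylpropanoic acid carrying rings A, B and C loses its carboxyl carbon as CO2, and its former α-carbon bonds as a primary radical to a C–H carbon of the quinone.
- The acid is assembled from the middle outward: the B–O–C diaryl ether by fluoride displacement on 4-fluorobenzaldehyde, then the A–B bridge by olefination of that aldehyde and hydrogenation.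
- No ring is built: four bought benzene rings are joined in the order B–O–C, A–B, C–D. The end game is quinone reduction and cleavage of two aryl methyl ethers.
- The target has no stereocentre; the E double bond of stilbene 6 is the only stereo element and is removed by hydrogenation.

Key step: step 6

**Route**

Step 1
Reactants: 1 3-(3-hydroxy-4-methoxyphenyl)propanoic acid
Product: 2 methyl 3-(3-hydroxy-4-methoxyphenyl)propanoate
Conditions: MeOH, cat. H2SO4, reflux
Reagents that add atoms: methanol, CO
Why: Fischer esterification, driven by the large excess of methanol, should mask the acid against the bases of the next steps while leaving the phenol free for ether formation.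

Step 2
Reactants: 2 methyl 3-(3-hydroxy-4-methoxyphenyl)propanoate; 3 4-fluorobenzaldehyde
Product: 4 methyl 3-[3-(4-formylphenoxy)-4-methoxyphenyl]propanoate
Conditions: K2CO3 (2 equiv), anhydrous DMF, 110 °C
Reagents that add atoms: none
Why: Nucleophilic aromatic substitution by addition–elimination: the phenoxide of 2 adds para to the formyl group of 3, which stabilises the Meisenheimer intermediate, and fluoride leaves; anhydrous carbonate should not touch the methyl ester.

Step 3
Reactants: 4 methyl 3-[3-(4-formylphenoxy)-4-methoxyphenyl]propanoate; 5 diethyl (3-methoxybenzyl)phosphonate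
Product: 6 methyl 3-(4-methoxy-3-{4-[(E)-2-(3-methoxyphenyl)ethenyl]phenoxy}phenyl)propanoate
Conditions: NaOMe (1.3 equiv), DMF, 0 °C to rt
Reagents that add atoms: none
Why: Horner–Wadsworth–Emmons olefination: the benzylic phosphonate anion adds to the non-enolisable aldehyde and diethyl phosphate is eliminated to give mainly the E-stilbene; methoxide matches the methyl ester, so any alkoxide exchange at the ester is degenerate.

Step 4
Reactants: 6 methyl 3-(4-methoxy-3-{4-[(E)-2-(3-methoxyphenyl)ethenyl]phenoxy}phenyl)propanoate
Product: 7 methyl 3-(4-methoxy-3-{4-[2-(3-methoxyphenyl)ethyl]phenoxy}phenyl)propanoate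
Conditions: H2 (1 atm), 10% Pd/C, EtOAc, rt
Reagents that add atoms: none
Why: Heterogeneous catalytic hydrogenation should saturate the conjugated C=C only, since the ester, the anisole ethers and the diaryl ether are inert at ambient pressure and temperature; the alkene geometry becomes irrelevant.

Step 5
Reactants: 7 methyl 3-(4-methoxy-3-{4-[2-(3-methoxyphenyl)ethyl]phenoxy}phenyl)propanoate
Product: 8 3-(4-methoxy-3-{4-[2-(3-methoxyphenyl)ethyl]phenoxy}phenyl)propanoic acid
Conditions: LiOH·H2O (3 equiv), THF/MeOH/H2O, rt; then 1 M HCl to pH 2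
Reagents that add atoms: lithium hydroxide, [Li+].[OH-]
Why: Saponification by hydroxide addition at the ester carbonyl and loss of methoxide should free the carboxylic acid needed as the radical precursor; nothing else in 7 is base-labile.

Step 6
Reactants: 8 3-(4-methoxy-3-{4-[2-(3-methoxyphenyl)ethyl]phenoxy}phenyl)propanoic acid; 9 1,4-benzoquinone
Product: 10 2-[2-(4-methoxy-3-{4-[2-(3-methoxyphenyl)ethyl]phenoxy}phenyl)ethyl]cyclohexa-2,5-diene-1,4-dione
Conditions: 9 (3 equiv), AgNO3 (0.2 equiv), (NH4)2S2O8 (1.5 equiv, aqueous solution added slowly), MeCN/H2O, 65 °C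
Reagents that add atoms: none
Why: Persulfate oxidises monovalent silver to divalent silver, which removes one electron from the carboxylate of 8; the acyloxy radical loses CO2 and leaves the primary 2-arylethyl radical centred on the former α-carbon of the acid. This nucleophilic radical adds to a C=C carbon of the electron-poor quinone 9, and the adduct radical is oxidised (by persulfate, divalent silver or a second quinone) and deprotonated, which restores the quinone with the new C–C bond in place. The closest known reaction type is the silver-catalysed persulfate decarboxylative alkylation of quinones by aliphatic carboxylic acids, a Minisci-type homolytic substitution for which simple 3-arylpropanoic acids are established partners. No ring is closed and no stereocentre is formed, and the 1,2-aryl shift open to a 2-arylethyl radical would only return the same radical. The step needs monoalkylation and oxidation at the carboxylate rather than at the alkoxyarenes: the four C–H carbons of 9 are equivalent so only one regioisomer can form, the excess of 9 intercepts the radical before product 10 can be alkylated again, and slow addition of the oxidant with only catalytic silver keeps the standing level of strong oxidant low.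

Step 7
Reactants: 10 2-[2-(4-methoxy-3-{4-[2-(3-methoxyphenyl)ethyl]phenoxy}phenyl)ethyl]cyclohexa-2,5-diene-1,4-dione
Product: 11 2-[2-(4-methoxy-3-{4-[2-(3-methoxyphenyl)ethyl]phenoxy}phenyl)ethyl]benzene-1,4-diol
Conditions: Na2S2O4 (excess), EtOAc/H2O, rt, under argon
Reagents that add atoms: none
Why: Dithionite reduction of a quinone to its hydroquinone is a fast two-electron, two-proton transfer that should leave the aryl ethers untouched and spares the quinone from the Lewis acid of the last step.

Step 8
Reactants: 11 2-[2-(4-methoxy-3-{4-[2-(3-methoxyphenyl)ethyl]phenoxy}phenyl)ethyl]benzene-1,4-diol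
Product: 12 2-[2-(4-hydroxy-3-{4-[2-(3-hydroxyphenyl)ethyl]phenoxy}phenyl)ethyl]benzene-1,4-diol (target CNP0300581.0)
Conditions: BBr3 (6 equiv), CH2Cl2, −78 °C to rt, argon; then degassed ice-water
Reagents that add atoms: none
Why: Lewis acid cleavage of aryl methyl ethers: BBr3 coordinates each methoxy oxygen and bromide removes the methyl group by SN2 attack, while the diaryl ether offers no sp3 carbon and should survive; the excess reagent allows for the two free hydroxyls, and water hydrolyses the aryl borates.

**Compound list**

1 | 3-(3-hydroxy-4-methoxyphenyl)propanoic acid | COc1ccc(CCC(=O)O)cc1O | starting material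
2 | methyl 3-(3-hydroxy-4-methoxyphenyl)propanoate | COc1ccc(CCC(=O)OC)cc1O | intermediate
3 | 4-fluorobenzaldehyde | O=Cc1ccc(F)cc1 | starting material
4 | methyl 3-[3-(4-formylphenoxy)-4-methoxyphenyl]propanoate | COC(=O)CCc1ccc(OC)c(Oc2ccc(C=O)cc2)c1 | intermediate
5 | diethyl (3-methoxybenzyl)phosphonate | CCOP(=O)(OCC)Cc1cccc(OC)c1 | starting material
6 | methyl 3-(4-methoxy-3-{4-[(E)-2-(3-methoxyphenyl)ethenyl]phenoxy}phenyl)propanoate | COC(=O)CCc1ccc(OC)c(Oc2ccc(/C=C/c3cccc(OC)c3)cc2)c1 | intermediate
7 | methyl 3-(4-methoxy-3-{4-[2-(3-methoxyphenyl)ethyl]phenoxy}phenyl)propanoate | COC(=O)CCc1ccc(OC)c(Oc2ccc(CCc3cccc(OC)c3)cc2)c1 | intermediate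
8 | 3-(4-methoxy-3-{4-[2-(3-methoxyphenyl)ethyl]phenoxy}phenyl)propanoic acid | O=C(O)CCc1ccc(OC)c(Oc2ccc(CCc3cccc(OC)c3)cc2)c1 | intermediate
9 | 1,4-benzoquinone | O=C1C=CC(=O)C=C1 | starting material
10 | 2-[2-(4-methoxy-3-{4-[2-(3-methoxyphenyl)ethyl]phenoxy}phenyl)ethyl]cyclohexa-2,5-diene-1,4-dione | COc1cccc(CCc2ccc(Oc3cc(CCC4=CC(=O)C=CC4=O)ccc3OC)cc2)c1 | intermediate
11 | 2-[2-(4-methoxy-3-{4-[2-(3-methoxyphenyl)ethyl]phenoxy}phenyl)ethyl]benzene-1,4-diol | COc1cccc(CCc2ccc(Oc3cc(CCc4cc(O)ccc4O)ccc3OC)cc2)c1 | intermediate
12 | 2-[2-(4-hydroxy-3-{4-[2-(3-hydroxyphenyl)ethyl]phenoxy}phenyl)ethyl]benzene-1,4-diol (CNP0300581.0) | Oc1cccc(CCc2ccc(Oc3cc(CCc4cc(O)ccc4O)ccc3O)cc2)c1 | target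

**Step count and risks**

Total step count: 8 steps.
Longest linear sequence: 8 steps (1 to 12); compounds 3, 5 and 9 enter as bought partners.

Steps most likely to fail:

1. Step 6 (key step). One-electron oxidation of the alkoxy-substituted rings, ring C above all, by divalent silver or sulfate radical anion may compete with oxidation of the carboxylate and lead to lactonisation onto ring C or to oligomers; a second alkylation of the quinone is also possible. The fallback sets out from acid 8 and makes the same bond with loss of the same carbon, but under reducing conditions. Acid 8 would be condensed with N-hydroxyphthalimide (N,N'-diisopropylcarbodiimide, cat. DMAP, CH2Cl2) to the redox-active ester 1,3-dioxoisoindolin-2-yl 3-(4-methoxy-3-{4-[2-(3-methoxyphenyl)ethyl]phenoxy}phenyl)propanoate F1. Nickel-catalysed decarboxylative cross-electrophile coupling of this ester with 2-iodo-1,4-dimethoxybenzene (NiBr2(dme), 4,4'-di-tert-butyl-2,2'-bipyridine, Zn dust, DMA, rt) should give the tetramethyl ether 1,4-dimethoxy-2-[2-(4-methoxy-3-{4-[2-(3-methoxyphenyl)ethyl]phenoxy}phenyl)ethyl]benzene F2. BBr3 in CH2Cl2 would then cleave all four methyl ethers, so the fallback comes back to the route at target 12 and bypasses 10 and 11.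

2. Step 8. Ether cleavage may stop short because the two free hydroxyls tie up the boron reagent, and the electron-rich hydroquinone ring may be air-oxidised back to the quinone or to dark polymer during aqueous work-up and chromatography. The fallback sets out from hydroquinone 11 and masks ring D through the harsh step. Acetylation (Ac2O, pyridine, cat. DMAP) should give 2-[2-(4-methoxy-3-{4-[2-(3-methoxyphenyl)ethyl]phenoxy}phenyl)ethyl]-1,4-phenylene diacetate F3. BBr3 in CH2Cl2 from −78 °C to 0 °C should cleave the two methyl ethers to 2-[2-(4-hydroxy-3-{4-[2-(3-hydroxyphenyl)ethyl]phenoxy}phenyl)ethyl]-1,4-phenylene diacetate F4; any acetate lost at this stage is harmless. Transesterification with HCl in degassed methanol would remove the acetates, and the fallback comes back at target 12.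

3. Step 3. Methoxide may deprotonate the carbon next to the methyl ester, so that Claisen-type self-condensation or aldol addition to the aldehyde competes with the slower formation and addition of the weakly stabilised benzylic phosphonate anion. The fallback sets out from aldehyde 4 and builds the A–B bridge through an alkyne. Ohira–Bestmann homologation (dimethyl (1-diazo-2-oxopropyl)phosphonate, K2CO3, MeOH, rt) should give methyl 3-[3-(4-ethynylphenoxy)-4-methoxyphenyl]propanoate F5. Sonogashira coupling with 3-iodoanisole (PdCl2(PPh3)2, CuI, Et3N, THF) should give methyl 3-(4-methoxy-3-{4-[(3-methoxyphenyl)ethynyl]phenoxy}phenyl)propanoate F6. Hydrogenation of the triple bond (H2, Pd/C, EtOAc) comes back to the route at ester 7, skipping 6.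

**Further compounds**

F1 | step 6 | 1,3-dioxoisoindolin-2-yl 3-(4-methoxy-3-{4-[2-(3-methoxyphenyl)ethyl]phenoxy}phenyl)propanoate | COc1cccc(CCc2ccc(Oc3cc(CCC(=O)ON4C(=O)c5ccccc5C4=O)ccc3OC)cc2)c1
F2 | step 6 | 1,4-dimethoxy-2-[2-(4-methoxy-3-{4-[2-(3-methoxyphenyl)ethyl]phenoxy}phenyl)ethyl]benzene | COc1cccc(CCc2ccc(Oc3cc(CCc4cc(OC)ccc4OC)ccc3OC)cc2)c1
F3 | step 8 | 2-[2-(4-methoxy-3-{4-[2-(3-methoxyphenyl)ethyl]phenoxy}phenyl)ethyl]-1,4-phenylene diacetate | COc1cccc(CCc2ccc(Oc3cc(CCc4cc(OC(C)=O)ccc4OC(C)=O)ccc3OC)cc2)c1
F4 | step 8 | 2-[2-(4-hydroxy-3-{4-[2-(3-hydroxyphenyl)ethyl]phenoxy}phenyl)ethyl]-1,4-phenylene diacetate | Oc1cccc(CCc2ccc(Oc3cc(CCc4cc(OC(C)=O)ccc4OC(C)=O)ccc3O)cc2)c1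
F5 | step 3 | methyl 3-[3-(4-ethynylphenoxy)-4-methoxyphenyl]propanoate | COC(=O)CCc1ccc(OC)c(Oc2ccc(C#C)cc2)c1
F6 | step 3 | methyl 3-(4-methoxy-3-{4-[(3-methoxyphenyl)ethynyl]phenoxy}phenyl)propanoate | COC(=O)CCc1ccc(OC)c(Oc2ccc(C#Cc3cccc(OC)c3)cc2)c1
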